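The target is numbered as a bicyclo[3.2.1]oct-2-en-8-one: C1 (allyl), C2=C3(OMe), C4 (OAc), C5 (OMe), C6 (aryl), C7 (methyl), C8 (C=O). Everything rests on the C4–C5 bond: C4–O and the C8 carbonyl are an aldol pair across C5, and the cis C2=C3 bond lets both be stored as one enol δ-lactone (C8–O–C4=O) fused to the preformed five-membered ring C1–C8–C5–C6–C7. One hydride equivalent releases the C4 aldehyde and the C8–O/C5 aluminium enolate, which close the six-membered carbocycle C1–C2–C3–C4–C5–C8 last, set C4 and C5 through a chelate, and are acetylated in the same flask.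

Key step: step 8

Remark on the chemistry: the silyloxy enone, the aryl Grignard reagent, allyl methyl carbonate and methoxyacetic acid are taken as purchasable; the methoxy-bearing carbon next to the ketone in the monocyclic intermediates is drawn as the trans isomer, but it is enolisable and is erased in step 7, so it need not be controlled. Ar = 3,4-dimethoxyphenyl; monocyclic ketones are numbered C1 (C=O), C2 (O-bearing), C3 (aryl), C4 (methyl), C5.

Step 1
Reactants: 1 (S)-4-(tert-butyldimethylsilyloxy)cyclopent-2-en-1-one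
Product: 3 (S)-4-methylcyclopent-2-en-1-one, via TBS-oxy ketone 2 (not isolated)
Conditions: MeMgBr, CuBr·SMe2 (10 mol %), THF, −78 °C; H2O; crude 2, DBU, CH2Cl2, 0 °C
Reagents that add atoms: methylmagnesium bromide, C[Mg]Br
Why: Copper-catalysed conjugate addition should place the methyl group anti to the silyloxy group, and DBU then enolises 2 towards C5 and expels silanolate (E1cB, conjugate addition–elimination), so the enone is transposed and the methyl-bearing carbon of 3 takes the configuration dictated by 1.

Step 2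
Reactants: 3 (S)-4-methylcyclopent-2-en-1-one; 4 3,4-dimethoxyphenylmagnesium bromide
Product: 7 (2S,3S,4S)-3-(3,4-dimethoxyphenyl)-2-hydroxy-4-methylcyclopentan-1-one, via silyl enol ether 5 (not isolated), via TMS-oxy ketone 6 (not isolated)
Conditions: 4, CuBr·SMe2 (5 mol %), Me3SiCl, THF, −78 °C; then mCPBA, CH2Cl2, −20 °C; then aq. HCl (cat.), THF, 0 °C
Reagents that add atoms: 3-chloroperbenzoic acid, OOC(=O)c1cccc(Cl)c1
Why: Copper-catalysed conjugate addition with Me3SiCl trapping should occur anti to the 4-methyl group (aryl and methyl trans) and give the enol ether regiospecifically at C1–C2, whose Rubottom oxidation from the face opposite the aryl group installs the C2 oxygen.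

Step 3
Reactants: 7 (2S,3S,4S)-3-(3,4-dimethoxyphenyl)-2-hydroxy-4-methylcyclopentan-1-one
Product: 8 (2S,3S,4S)-3-(3,4-dimethoxyphenyl)-2-methoxy-4-methylcyclopentan-1-one
Conditions: MeOTf, 2,6-di-tert-butyl-4-methylpyridine, CH2Cl2, 0 °C → rt
Reagents that add atoms: methyl trifluoromethanesulfonate, COS(=O)(=O)C(F)(F)F
Why: Methyl triflate with a hindered, non-nucleophilic pyridine base methylates the secondary hydroxyl (O-alkylation) without forming an enolate, so the acyloin should not isomerise and no stereocentre is touched.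

Step 4
Reactants: 8 (2S,3S,4S)-3-(3,4-dimethoxyphenyl)-2-methoxy-4-methylcyclopentan-1-one
Product: 9 3-(3,4-dimethoxyphenyl)-5-(hydroxymethylene)-2-methoxy-4-methylcyclopentan-1-one (C2–C4 as in 8; enol form of the 5-formyl ketone)
Conditions: NaH, HCO2Et, THF, 0 °C → rt; then aq. HCl
Reagents that add atoms: ethyl formate, CCOC=O
Why: The crossed Claisen condensation with ethyl formate is reversible and can rest only at the C5 methylene, where the product is held as its stabilised enolate, so formylation should be regioselective; C3 and C4 are not acidic and C2 can at most settle into the trans arrangement already drawn.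

Step 5
Reactants: 9 3-(3,4-dimethoxyphenyl)-5-(hydroxymethylene)-2-methoxy-4-methylcyclopentan-1-one; 10 allyl methyl carbonate
Product: 11 5-allyl-3-(3,4-dimethoxyphenyl)-5-formyl-2-methoxy-4-methylcyclopentan-1-one (allyl trans to the 4-methyl group and cis to aryl; formyl cis to the 4-methyl group)
Conditions: Pd(PPh3)4 (5 mol %), THF, rt
Reagents that add atoms: none
Why: Tsuji–Trost allylation under neutral conditions should give C-allylation of the soft formyl-ketone enolate, the allyl electrophile approaching C5 anti to the adjacent 4-methyl group, which sets the quaternary centre with allyl trans and formyl cis to that methyl group.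

Step 6
Reactants: 11 5-allyl-3-(3,4-dimethoxyphenyl)-5-formyl-2-methoxy-4-methylcyclopentan-1-one; 12 methoxyacetic acid
Product: 13 3-[1-allyl-4-(3,4-dimethoxyphenyl)-3-methoxy-5-methyl-2-oxocyclopentyl]-3-hydroxy-2-methoxypropanoic acid (ring centres as in 11; mixture at the two side-chain centres)
Conditions: 12, LiN(i-Pr)2 (2 equiv), THF, −78 → 0 °C; then 11, −78 °C; AcOH, −78 °C
Reagents that add atoms: none
Why: Aldol addition of the lithium enediolate of methoxyacetic acid should occur at the aldehyde, which is far more electrophilic than the ketone flanked by a quaternary and a methoxy-bearing carbon; the two new centres are left uncontrolled on purpose because both become sp2 in step 7.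

Step 7
Reactants: 13 3-[1-allyl-4-(3,4-dimethoxyphenyl)-3-methoxy-5-methyl-2-oxocyclopentyl]-3-hydroxy-2-methoxypropanoic acid
Product: 15 4a-allyl-6-(3,4-dimethoxyphenyl)-3,7-dimethoxy-5-methyl-5,6-dihydrocyclopenta[b]pyran-2(4aH)-one (4a-allyl trans to 5-methyl; 5-methyl trans to 6-aryl), via trifluoroacetoxy lactone 14 (not isolated)
Conditions: (CF3CO)2O, CH2Cl2, 0 °C; then i-Pr2NEt, 0 °C → rt
Reagents that add atoms: none
Why: The anhydride acylates the hydroxyl and turns the acid into a mixed anhydride that is trapped by the ketone oxygen, loss of the C2 proton giving the enol δ-lactone (enol lactonisation of a δ-keto acid), and the amine then eliminates trifluoroacetate by E1cB inside the ring, so the new double bond is necessarily cis.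

Step 8
Reactants: 15 4a-allyl-6-(3,4-dimethoxyphenyl)-3,7-dimethoxy-5-methyl-5,6-dihydrocyclopenta[b]pyran-2(4aH)-one
Product: 19 (1S,4S,5S,6S,7R)-1-allyl-6-(3,4-dimethoxyphenyl)-3,5-dimethoxy-7-methyl-8-oxobicyclo[3.2.1]oct-2-en-4-yl acetate, via aluminium lactolate 16 (not isolated), via aluminium enolate 17 (not isolated), via aluminium aldolate 18 (not isolated)
Conditions: i-Bu2AlH (1.05 equiv), CH2Cl2, −78 → −30 °C; then pyridine, DMAP, Ac2O, −78 → 0 °C
Reagents that add atoms: acetic anhydride, CC(=O)OC(C)=O
Why: i-Bu2AlH adds once to the lactone carbonyl (the future C4); on warming, hemiacetal 16 expels the enol oxygen, which gives in one event the C4 aldehyde, held cis to C1 by the ring-derived C2=C3 bond, and the regiodefined C8–O–Al enolate at C5 (17); these combine by intramolecular aldol addition to 18, which is acetylated on oxygen in the flask. The closest known reaction type is the reductive aldol cyclisation of enol δ-lactones of 2-(2-carboxyethyl)cycloalkanones to bridged ketols with hydride reagents, followed by acetylation of the aluminium alkoxide as in reductive acetylation of esters. The six-membered carbocycle C1–C2–C3–C4–C5–C8 is closed at C4–C5 in a 6-(enolendo)-exo-trig mode. C5 is controlled by the tether: the aldehyde hangs from C1 on the face of the 7-methyl group, so C4 can only be delivered to that face and the 5-methoxy group ends cis to the 6-aryl group; C4 is controlled by the closed chair-like transition state in which aluminium bridges the aldehyde and enolate oxygens, which places C4–O gauche to C8 and anti to C6. The step needs a single 1,2-hydride transfer without a second reduction, which one equivalent at −78 °C should secure because the hemiacetal survives until the hydride is spent; it also needs enolisation at C5 only and a cis enal, and both are built into the enol lactone.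

Compound list
1 | (S)-4-(tert-butyldimethylsilyloxy)cyclopent-2-en-1-one | O=C1C=C[C@@H](O[Si](C)(C)C(C)(C)C)C1 | starting material
2 | (3S,4S)-4-(tert-butyldimethylsilyloxy)-3-methylcyclopentan-1-one (methyl trans to silyloxy) | O=C1C[C@H](C)[C@@H](O[Si](C)(C)C(C)(C)C)C1 | intermediate
3 | (S)-4-methylcyclopent-2-en-1-one | O=C1C=C[C@@H](C)C1 | intermediate
4 | 3,4-dimethoxyphenylmagnesium bromide | COc1ccc([Mg]Br)cc1OC | starting material
5 | [3-(3,4-dimethoxyphenyl)-4-methylcyclopent-1-en-1-yl]oxytrimethylsilane (aryl and methyl trans) | C[Si](C)(C)OC1=C[C@H](c2ccc(OC)c(OC)c2)[C@@H](C)C1 | intermediate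
6 | 3-(3,4-dimethoxyphenyl)-4-methyl-2-(trimethylsilyloxy)cyclopentan-1-one (2,3-trans, 3,4-trans) | O=C1[C@@H](O[Si](C)(C)C)[C@H](c2ccc(OC)c(OC)c2)[C@@H](C)C1 | intermediate
7 | (2S,3S,4S)-3-(3,4-dimethoxyphenyl)-2-hydroxy-4-methylcyclopentan-1-one | O=C1[C@@H](O)[C@H](c2ccc(OC)c(OC)c2)[C@@H](C)C1 | intermediate
8 | (2S,3S,4S)-3-(3,4-dimethoxyphenyl)-2-methoxy-4-methylcyclopentan-1-one | O=C1[C@@H](OC)[C@H](c2ccc(OC)c(OC)c2)[C@@H](C)C1 | intermediate
9 | 3-(3,4-dimethoxyphenyl)-5-(hydroxymethylene)-2-methoxy-4-methylcyclopentan-1-one (C2–C4 as in 8) | O=C1[C@@H](OC)[C@H](c2ccc(OC)c(OC)c2)[C@@H](C)C1=CO | intermediate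
10 | allyl methyl carbonate | C=CCOC(=O)OC | starting material
11 | 5-allyl-3-(3,4-dimethoxyphenyl)-5-formyl-2-methoxy-4-methylcyclopentan-1-one (allyl trans to 4-methyl, cis to aryl) | C=CC[C@]1(C=O)C(=O)[C@@H](OC)[C@H](c2ccc(OC)c(OC)c2)[C@H]1C | intermediate
12 | methoxyacetic acid | COCC(=O)O | starting material
13 | 3-[1-allyl-4-(3,4-dimethoxyphenyl)-3-methoxy-5-methyl-2-oxocyclopentyl]-3-hydroxy-2-methoxypropanoic acid (side-chain centres as a mixture) | C=CC[C@]1(C(O)C(OC)C(=O)O)C(=O)[C@@H](OC)[C@H](c2ccc(OC)c(OC)c2)[C@H]1C | intermediate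
14 | 4a-allyl-6-(3,4-dimethoxyphenyl)-3,7-dimethoxy-5-methyl-4-(trifluoroacetoxy)-3,4,5,6-tetrahydrocyclopenta[b]pyran-2(4aH)-one | C=CC[C@]12C(OC(=O)C(F)(F)F)C(OC)C(=O)OC1=C(OC)[C@H](c1ccc(OC)c(OC)c1)[C@H]2C | intermediate
15 | 4a-allyl-6-(3,4-dimethoxyphenyl)-3,7-dimethoxy-5-methyl-5,6-dihydrocyclopenta[b]pyran-2(4aH)-one (enol δ-lactone; allyl trans to 5-methyl, cis to 6-aryl) | C=CC[C@]12C=C(OC)C(=O)OC1=C(OC)[C@H](c1ccc(OC)c(OC)c1)[C@H]2C | intermediate
16 | diisobutylaluminium lactolate of 15 (hydride added at the lactone carbon) | C=CC[C@]12C=C(OC)C(O[Al](CC(C)C)CC(C)C)OC1=C(OC)[C@H](c1ccc(OC)c(OC)c1)[C@H]2C | intermediate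
17 | diisobutylaluminium enolate of the ring-opened keto-enal (formyl cis to the ring carbon across the enol ether double bond) | C=CC[C@]1(/C=C(/OC)\C=O)C(O[Al](CC(C)C)CC(C)C)=C(OC)[C@H](c2ccc(OC)c(OC)c2)[C@H]1C | intermediate
18 | diisobutylaluminium alkoxide of the bicyclic C4 ketol (configuration as in 19) | C=CC[C@]12C=C(OC)[C@H](O[Al](CC(C)C)CC(C)C)[C@](OC)(C1=O)[C@H](c1ccc(OC)c(OC)c1)[C@H]2C | intermediate
19 | (1S,4S,5S,6S,7R)-1-allyl-6-(3,4-dimethoxyphenyl)-3,5-dimethoxy-7-methyl-8-oxobicyclo[3.2.1]oct-2-en-4-yl acetate (4-acetoxy on the side of the C8 carbonyl; 6-aryl anti and 7-methyl syn to the C2–C4 bridge) | C=CC[C@]12C=C(OC)[C@H](OC(C)=O)[C@](OC)(C1=O)[C@H](c1ccc(OC)c(OC)c1)[C@H]2C | target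

Total step count: 8
Longest linear sequence: 8 steps (1 → 19)

Steps most likely to fail

Step 8. The aluminium hemiacetal may survive until work-up, so that reduction is not followed by carbon–carbon bond formation, or the freed aldehyde may be reduced a second time. The fallback sets out from 15 and separates the two events. Reduction with i-Bu2AlH (1.0 equiv, toluene, −78 °C), quenched cold with methanol and aqueous potassium sodium tartrate, should give the isolated lactol F1, the ring tautomer of the cis keto-enal. LiN(SiMe3)2 (THF, −78 → −20 °C, AcOH quench) then opens F1 and closes the aldol through the lithium chelate to ketol F2. Ac2O, DMAP and pyridine acetylate F2, and the route is rejoined at 19.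

Step 7. β-Elimination in the open-chain mixed anhydride may precede capture by the ketone and leave a 2-methoxyacrylic acid whose carboxyl is trans to the ring and cannot lactonise; the enol lactone may also be lost to acid or to a thermal allyl shift. The fallback sets out from 13 and locks the cis geometry in an ordinary alcohol lactone. NaBH4 (MeOH, 0 °C) reduces the ring ketone, and acidic work-up closes hydroxy δ-lactone F3. MsCl and Et3N, then DBU, eliminate inside the ring to unsaturated δ-lactone F4. Excess i-Bu2AlH gives diol F5, with the hydroxymethyl group cis to the ring carbon. Swern oxidation of both hydroxyls gives cis keto-enal F6, which is closed with LiN(SiMe3)2 to ketol F2 and acetylated as above; the route is rejoined at 19.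

Step 6. The strongly basic enediolate may enolise the substrate instead of adding, and the lithium aldolate, a β-alkoxide on a fully substituted α-carbon, may fragment by retro-aldol cleavage before the quench. The fallback sets out from 11 and uses a Mukaiyama aldol, in which no basic alkoxide is formed. Silyl ketene acetal F7, made from methyl methoxyacetate with LiN(i-Pr)2 and Me3SiCl, is added under BF3·OEt2 (CH2Cl2, −78 °C) and gives after aqueous work-up hydroxy ester F8. Me3SnOH (1,2-dichloroethane, 60 °C) hydrolyses the ester under neutral conditions, and the route is rejoined at 13.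

Further compounds
F1 | step 8 | 4a-allyl-6-(3,4-dimethoxyphenyl)-3,7-dimethoxy-5-methyl-2,4a,5,6-tetrahydrocyclopenta[b]pyran-2-ol (lactol) | C=CC[C@]12C=C(OC)C(O)OC1=C(OC)[C@H](c1ccc(OC)c(OC)c1)[C@H]2C
F2 | step 8 | (1S,4S,5S,6S,7R)-1-allyl-6-(3,4-dimethoxyphenyl)-4-hydroxy-3,5-dimethoxy-7-methylbicyclo[3.2.1]oct-2-en-8-one (ketol) | C=CC[C@]12C=C(OC)[C@H](O)[C@](OC)(C1=O)[C@H](c1ccc(OC)c(OC)c1)[C@H]2C
F3 | step 7 | 4a-allyl-6-(3,4-dimethoxyphenyl)-4-hydroxy-3,7-dimethoxy-5-methylhexahydrocyclopenta[b]pyran-2-one (δ-lactone on the ring alcohol) | C=CC[C@]12C(O)C(OC)C(=O)OC1[C@@H](OC)[C@H](c1ccc(OC)c(OC)c1)[C@H]2C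
F4 | step 7 | 4a-allyl-6-(3,4-dimethoxyphenyl)-3,7-dimethoxy-5-methyl-5,6,7,7a-tetrahydrocyclopenta[b]pyran-2(4aH)-one | C=CC[C@]12C=C(OC)C(=O)OC1[C@@H](OC)[C@H](c1ccc(OC)c(OC)c1)[C@H]2C
F5 | step 7 | 2-allyl-4-(3,4-dimethoxyphenyl)-2-(3-hydroxy-2-methoxyprop-1-enyl)-5-methoxy-3-methylcyclopentan-1-ol (hydroxymethyl cis to the ring carbon) | C=CC[C@]1(/C=C(/OC)\CO)C(O)[C@@H](OC)[C@H](c2ccc(OC)c(OC)c2)[C@H]1C
F6 | step 7 | 3-[1-allyl-4-(3,4-dimethoxyphenyl)-3-methoxy-5-methyl-2-oxocyclopentyl]-2-methoxyprop-2-enal (formyl cis to the ring carbon) | C=CC[C@]1(/C=C(/OC)\C=O)C(=O)[C@@H](OC)[C@H](c2ccc(OC)c(OC)c2)[C@H]1C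
F7 | step 6 | 1,2-dimethoxy-1-(trimethylsilyloxy)ethene | COC=C(OC)O[Si](C)(C)C
F8 | step 6 | methyl 3-[1-allyl-4-(3,4-dimethoxyphenyl)-3-methoxy-5-methyl-2-oxocyclopentyl]-3-hydroxy-2-methoxypropanoate | C=CC[C@]1(C(O)C(OC)C(=O)OC)C(=O)[C@@H](OC)[C@H](c2ccc(OC)c(OC)c2)[C@H]1C
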